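Numbering: chromane numbering of the target is used throughout (O1, C2, C3, C4, C4a, C5, C6, C7, C8, C8a); C6 is the quaternary carbon and C8 carries the hexanoic acid chain.
Bonds cut, in retrosynthetic order: C6–prenyl; O1–C2 and C4–C4a (a 3-methylbut-2-enoyl unit); C4a–C8a together with C5–C6 (benzannulation); C8a–C6 and C7–C8 of a cyclobutenone (ketene + ynol ether); the cyclobutane C–C bond next to a nitrile (epoxynitrile cyclisation).
Enabling feature: the carbocycle C4a–C5–C6–C7–C8–C8a is a masked phloroglucinol whose oxygens on C5, C7 and C8a alternate with carbon substituents on C4a, C6 and C8. O8a can therefore come from a ketene carbonyl and O7 and O5 from two siloxyalkynes, and the C4a–C5 pair can be inserted as a siloxyacetylene into the C8a–C6 bond of a four-membered ring made of C8a, C6, C7 and C8.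
Forward order: cyclobutane, then its siloxyalkyne; cyclobutenone; benzene ring with only the oxygen on C8a free; pyranone ring; dearomatisation at C6; free acid.
Stereochemistry: the cyclobutane CH–CH2 centre comes from a catalytically resolved (R)-epoxide (inversion on ring closure) and its neighbour from thermodynamic trans equilibration; the side-chain centre from catalytic desymmetrisation of 3-propylglutaric anhydride; C6 from ligand-controlled palladium prenylation of the flat phenol.
Key step: step 14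

Remarks on the chemistry (assumptions):
- salen = N,N'-bis(3,5-di-tert-butylsalicylidene)cyclohexane-1,2-diamine dianion; the (R,R) cobalt complex is assumed to hydrolyse the (S)-epoxide faster, as with simple 1-alkyloxiranes; if the sense is opposite, the (S,S) complex is used.
- (DHQD)2AQN is assumed to open the anhydride to the (3S)-hemiester 23; if the sense is opposite, the pseudoenantiomer (DHQ)2AQN is used.
- The bisphosphine ligand in step 18 is used as whichever antipode gives the 6R epimer.
- Reagents named without a compound number are commercial.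

Step 1
Reactants: 1 2,2-dimethylpent-4-enal
Product: 2 3,3-dimethylhex-5-enenitrile
Conditions: TosMIC (1.1 equiv), t-BuOK (2.2 equiv), DME, −40 °C → rt; then MeOH, reflux
Reagents that add atoms: tosylmethyl isocyanide, [C-]#[N+]CS(=O)(=O)c1ccc(C)cc1
Why: van Leusen reductive cyanation, in which the TosMIC anion adds to the non-enolisable aldehyde and methanolysis of the adduct expels formate and sulfinate, should give the one-carbon-longer nitrile without touching the alkene.

Step 2
Reactants: 2 3,3-dimethylhex-5-enenitrile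
Product: 3 rac-3,3-dimethyl-4-(oxiran-2-yl)butanenitrile
Conditions: mCPBA (1.2 equiv), NaHCO3, CH2Cl2, 0 °C → rt
Reagents that add atoms: 3-chloroperoxybenzoic acid, OOC(=O)c1cccc(Cl)c1
Why: Prilezhaev epoxidation of the only alkene should give the racemic terminal epoxide, the nitrile being inert to the peracid.

Step 3
Reactants: 3 rac-3,3-dimethyl-4-(oxiran-2-yl)butanenitrile
Product: 4 3,3-dimethyl-4-[(2R)-oxiran-2-yl]butanenitrile
Conditions: (R,R)-(salen)Co(OAc) (0.5 mol%), H2O (0.55 equiv), THF, 0 °C → rt; epoxide separated from the diol by distillation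
Reagents that add atoms: none
Why: Jacobsen hydrolytic kinetic resolution, in which the chiral cobalt salen complex hydrolyses one enantiomer of a terminal epoxide much faster than the other, should leave the (R)-epoxide and so set the first stereocentre by catalysis.

Step 4
Reactants: 4 3,3-dimethyl-4-[(2R)-oxiran-2-yl]butanenitrile
Product: 5 (1S,4R)-4-(hydroxymethyl)-2,2-dimethylcyclobutane-1-carbonitrile
Conditions: KN(SiMe3)2 (1.2 equiv), toluene, 0 °C → rt; aq. NH4Cl
Reagents that add atoms: none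
Why: Stork epoxynitrile cyclisation, in which the nitrile anion opens the epoxide at its internal carbon in the 4-exo mode (collinear SN2 geometry, helped by the gem-dimethyl group, whereas 5-endo attack is geometrically disfavoured), should close the cyclobutane with inversion at the carbinyl ring carbon; the nitrile-bearing carbon is expected trans and its configuration is in any case fixed by the equilibration in step 6.

Step 5
Reactants: 5 (1S,4R)-4-(hydroxymethyl)-2,2-dimethylcyclobutane-1-carbonitrile; 6 ethynyl(trimethyl)silane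
Product: 9 (1S,4S)-2,2-dimethyl-4-[3-(trimethylsilyl)prop-2-yn-1-yl]cyclobutane-1-carbonitrile, via lithium silylacetylide 7 (not isolated), via triflate 8 (not isolated)
Conditions: Tf2O (1.1 equiv), pyridine (1.3 equiv), CH2Cl2, −78 °C, cold aqueous wash; crude 8 added to 7 [from 6 (1.5 equiv) and n-BuLi (1.4 equiv), THF, −78 °C], DMPU, −78 → −20 °C
Reagents that add atoms: none
Why: SN2 displacement of the primary triflate by the lithium silylacetylide at low temperature should install the three-carbon arm faster than the acetylide can deprotonate the nitrile α-carbon, the silyl cap excluding the dilithium acetylide and the double alkylation that the parent acetylide can give, and no stereocentre is touched (the descriptor of the ring carbon changes only by priority).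

Step 6
Reactants: 9 (1S,4S)-2,2-dimethyl-4-[3-(trimethylsilyl)prop-2-yn-1-yl]cyclobutane-1-carbonitrile
Product: 12 1-[(1S,4R)-2,2-dimethyl-4-(prop-2-yn-1-yl)cyclobutyl]ethan-1-one, via ketimine 10 (not isolated), via silyl ketone 11 (not isolated)
Conditions: MeLi (2.5 equiv), Et2O, 0 °C → rt; 1 M aq. HCl, THF, rt; crude 11, K2CO3 (0.5 equiv), MeOH, rt
Reagents that add atoms: methyllithium, C[Li]; water, O
Why: 1,2-addition of the organolithium to the nitrile and hydrolysis of the N-lithio ketimine should give the methyl ketone, and the methanolic carbonate then both cleaves the alkynyl C–Si bond and equilibrates the enolisable centre, placing the acetyl group trans to the propargyl arm next to the gem-dimethyl carbon (thermodynamic control relayed from the carbon set in step 4).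

Step 7
Reactants: 12 1-[(1S,4R)-2,2-dimethyl-4-(prop-2-yn-1-yl)cyclobutyl]ethan-1-one
Product: 13 (2R,3R)-1,1-dimethyl-2-(prop-1-en-2-yl)-3-(prop-2-yn-1-yl)cyclobutane
Conditions: Ph3PCH3Br (2 equiv), t-BuOK (1.9 equiv), THF, 0 °C → reflux
Reagents that add atoms: methyltriphenylphosphonium bromide, C[P+](c1ccccc1)(c1ccccc1)c1ccccc1.[Br-]
Why: Wittig methylenation should turn the acetyl group into the isopropenyl group; the ylide is too weak a base to remove the alkyne proton, and any enolisation only returns the trans ketone.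

Step 8
Reactants: 13 (2R,3R)-1,1-dimethyl-2-(prop-1-en-2-yl)-3-(prop-2-yn-1-yl)cyclobutane
Product: 16 triisopropyl({3-[(1S,2R)-3,3-dimethyl-2-(prop-1-en-2-yl)cyclobutyl]prop-1-yn-1-yl}oxy)silane, via lithium alkynide 14 (not isolated), via lithium ynolate 15 (not isolated)
Conditions: n-BuLi (1.05 equiv), THF, −78 °C; t-BuOOLi [from t-BuOOH and LiN(SiMe3)2, THF, −78 °C], −78 → 0 °C; i-Pr3SiOTf (1.1 equiv), −78 °C → rt
Reagents that add atoms: lithium tert-butyl peroxide, CC(C)(C)OO[Li]; triisopropylsilyl trifluoromethanesulfonate, CC(C)[Si](C(C)C)(C(C)C)OS(=O)(=O)C(F)(F)F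
Why: electrophilic oxygenation of the lithium alkynide by the lithium peroxide should give the ynolate, which the bulky silyl triflate captures on oxygen (the established one-flask route from terminal alkynes to 1-siloxy-1-alkynes), leaving the alkene and both stereocentres untouched.

Step 9
Reactants: 17 acetylene
Product: 20 (ethynyloxy)triisopropylsilane, via lithium acetylide 18 (not isolated), via lithium ethynolate 19 (not isolated)
Conditions: 17 (saturated THF solution), n-BuLi (1 equiv), −78 °C; t-BuOOLi [from t-BuOOH and LiN(SiMe3)2], −78 → −25 °C; i-Pr3SiOTf (1 equiv), −78 °C → rt; distillation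
Reagents that add atoms: lithium tert-butyl peroxide, CC(C)(C)OO[Li]; triisopropylsilyl trifluoromethanesulfonate, CC(C)[Si](C(C)C)(C(C)C)OS(=O)(=O)C(F)(F)F
Why: the same acetylide oxygenation and O-silylation as in step 8, run cold so that monolithium acetylide does not disproportionate, should give the parent siloxyacetylene.

Step 10
Reactants: 21 3-propylpentanedioic acid
Product: 22 4-propyloxane-2,6-dione
Conditions: Ac2O, reflux; excess reagent distilled off
Reagents that add atoms: none
Why: cyclodehydration of a glutaric acid by acetic anhydride gives the six-membered cyclic anhydride, a prochiral substrate.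

Step 11
Reactants: 22 4-propyloxane-2,6-dione
Product: 23 (3S)-3-(2-methoxy-2-oxoethyl)hexanoic acid
Conditions: MeOH (10 equiv), (DHQD)2AQN (10 mol%), Et2O, −40 °C; alkaloid removed by acid wash
Reagents that add atoms: methanol, CO
Why: cinchona-alkaloid-catalysed enantioselective alcoholysis of a prochiral cyclic anhydride (general-base activation of methanol by the quinuclidine nitrogen) should differentiate the two enantiotopic carbonyl groups and set the side-chain stereocentre, which is β to both carbonyls and cannot epimerise.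

Step 12
Reactants: 23 (3S)-3-(2-methoxy-2-oxoethyl)hexanoic acid
Product: 24 methyl (3R)-5-chloro-5-oxo-3-propylpentanoate
Conditions: (COCl)2 (1.3 equiv), DMF (cat.), CH2Cl2, 0 °C → rt; volatiles removed, used at once
Reagents that add atoms: oxalyl chloride, ClC(=O)C(Cl)=O
Why: acid chloride formation through the chloroiminium intermediate is mild enough to leave the methyl ester and the remote stereocentre intact, provided the product is not heated (the descriptor changes only by priority).

Step 13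
Reactants: 24 methyl (3R)-5-chloro-5-oxo-3-propylpentanoate; 16 triisopropyl({3-[(1S,2R)-3,3-dimethyl-2-(prop-1-en-2-yl)cyclobutyl]prop-1-yn-1-yl}oxy)silane
Product: 26 methyl (3R)-3-[3-{[(1S,2R)-3,3-dimethyl-2-(prop-1-en-2-yl)cyclobutyl]methyl}-4-oxo-2-[(triisopropylsilyl)oxy]cyclobut-2-en-1-yl]hexanoate (both epimers at the ring sp3 carbon), via ketene 25 (not isolated)
Conditions: 24 (1.5 equiv) added over 4 h to 16 and Et3N (2 equiv), toluene, rt → 40 °C; filtered, used without chromatography
Reagents that add atoms: none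
Why: dehydrochlorination gives the monosubstituted ketene, whose [2+2] cycloaddition with the siloxyalkyne (the oxygen-free alkyne carbon attacks the ketene carbonyl carbon) should give the 3-siloxycyclobutenone regiospecifically; the new ring stereocentre is not controlled and disappears in step 14.

Step 14
Reactants: 26 methyl (3R)-3-[3-{[(1S,2R)-3,3-dimethyl-2-(prop-1-en-2-yl)cyclobutyl]methyl}-4-oxo-2-[(triisopropylsilyl)oxy]cyclobut-2-en-1-yl]hexanoate; 20 (ethynyloxy)triisopropylsilane
Product: 31 methyl (3R)-3-[3-{[(1S,2R)-3,3-dimethyl-2-(prop-1-en-2-yl)cyclobutyl]methyl}-6-hydroxy-2,4-bis[(triisopropylsilyl)oxy]phenyl]hexanoate, via vinylketene 27 (not isolated), via vinylcyclobutenone 28 (not isolated), via dienylketene 29 (not isolated), via cyclohexadienone 30 (not isolated)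
Conditions: 20 (2 equiv), toluene, 80 °C then 110 °C, sealed tube
Reagents that add atoms: none
Why: On heating, 26 opens by a 4π-electrocyclic reaction (C8a–C8 cleaved) to vinylketene 27, whose ketene C=C adds 20 in a [2+2] cycloaddition to give 28 (new bonds C8a–C4a and C6–C5), which opens again (C8a–C6 cleaved) to dienylketene 29, closes by 6π-electrocyclisation (C8a–C8) to dienone 30 and tautomerises through the C8–H to phenol 31. The closest known reaction type is the Danheiser benzannulation of cyclobutenones with heteroatom-substituted alkynes, including its use of 3-siloxycyclobutenones and siloxyacetylenes to make resorcinol and phloroglucinol ethers. The four-membered ring of 28 closes by a ketene–alkyne [2+2] cycloaddition and the six-membered carbocycle by a thermal disrotatory 6π-electrocyclisation of the dienylketene. No new stereocentre survives (the sp3 C8 of 30 aromatises), and the three existing centres are neither α to a carbonyl nor part of the reacting π-system, so they should be carried through unchanged. The step needs regioselectivity in the [2+2] event, which the polarisation of the partners secures (the nucleophilic, oxygen-free carbon of 20 attacks the electrophilic ketene carbon C8a, so the siloxy-bearing carbon ends on C6), and it needs C4a and C7 cis across the C5=C6 bond of 29, which is reachable because the ring openings are reversible. The product carries the three ring oxygens differentiated (O on C8a free, O5 and O7 silylated), which later forces the pyranone to close on the oxygen of C8a.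

Step 15
Reactants: 31 methyl (3R)-3-[3-{[(1S,2R)-3,3-dimethyl-2-(prop-1-en-2-yl)cyclobutyl]methyl}-6-hydroxy-2,4-bis[(triisopropylsilyl)oxy]phenyl]hexanoate
Product: 32 methyl (3R)-3-[3-{[(1S,2R)-3,3-dimethyl-2-(prop-1-en-2-yl)cyclobutyl]methyl}-6-[(3-methylbut-2-enoyl)oxy]-2,4-bis[(triisopropylsilyl)oxy]phenyl]hexanoate
Conditions: 3-methylbut-2-enoyl chloride (1.3 equiv), pyridine, DMAP (cat.), CH2Cl2, 0 °C
Reagents that add atoms: 3-methylbut-2-enoyl chloride, CC(C)=CC(Cl)=O
Why: O-acylation of the only free phenol (on C8a) puts the five-carbon unit on the correct oxygen, and pyridine is used instead of a trialkylamine to avoid deconjugation of the acyl group through its vinylketene.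

Step 16
Reactants: 32 methyl (3R)-3-[3-{[(1S,2R)-3,3-dimethyl-2-(prop-1-en-2-yl)cyclobutyl]methyl}-6-[(3-methylbut-2-enoyl)oxy]-2,4-bis[(triisopropylsilyl)oxy]phenyl]hexanoate
Product: 34 methyl (3R)-3-[6-{[(1S,2R)-3,3-dimethyl-2-(prop-1-en-2-yl)cyclobutyl]methyl}-2,2-dimethyl-4-oxo-5,7-bis[(triisopropylsilyl)oxy]-3,4-dihydro-2H-chromen-8-yl]hexanoate, via hydroxyaryl enone 33 (not isolated)
Conditions: hν (254 nm), degassed cyclohexane, quartz, rt; then Et3N, MeOH, rt
Reagents that add atoms: none
Why: photo-Fries rearrangement (homolysis of the aryl ester bond, in-cage recombination at C4a, the only ring position bearing hydrogen, then tautomerisation) followed by base-catalysed 6-endo oxa-Michael addition of the C8a phenol to the enone should give the 2,2-dimethylchroman-4-one without any acid, and only on the oxygen of C8a because O5 is silylated.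

Step 17
Reactants: 34 methyl (3R)-3-[6-{[(1S,2R)-3,3-dimethyl-2-(prop-1-en-2-yl)cyclobutyl]methyl}-2,2-dimethyl-4-oxo-5,7-bis[(triisopropylsilyl)oxy]-3,4-dihydro-2H-chromen-8-yl]hexanoate
Product: 35 methyl (3R)-3-[6-{[(1S,2R)-3,3-dimethyl-2-(prop-1-en-2-yl)cyclobutyl]methyl}-5,7-dihydroxy-2,2-dimethyl-4-oxo-3,4-dihydro-2H-chromen-8-yl]hexanoate
Conditions: Bu4NF (2.5 equiv), AcOH (2.5 equiv), THF, 0 °C; used directly
Reagents that add atoms: none
Why: fluoride cleaves both aryl silyl ethers, and the acetic acid buffer keeps the liberated phenols protonated so that neither lactonisation onto the methyl ester nor retro-oxa-Michael opening of the pyranone should occur.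

Step 18
Reactants: 35 methyl (3R)-3-[6-{[(1S,2R)-3,3-dimethyl-2-(prop-1-en-2-yl)cyclobutyl]methyl}-5,7-dihydroxy-2,2-dimethyl-4-oxo-3,4-dihydro-2H-chromen-8-yl]hexanoate
Product: 36 methyl (3R)-3-[(6R)-6-{[(1S,2R)-3,3-dimethyl-2-(prop-1-en-2-yl)cyclobutyl]methyl}-5-hydroxy-2,2-dimethyl-6-(3-methylbut-2-en-1-yl)-4,7-dioxo-3,4,6,7-tetrahydro-2H-chromen-8-yl]hexanoate
Conditions: Pd2(dba)3·CHCl3 (2.5 mol%), trans-N,N'-(cyclohexane-1,2-diyl)bis[2-(diphenylphosphino)benzamide] (7.5 mol%) of the handedness that delivers the 6R epimer, 3-methylbut-2-en-1-yl acetate (1.2 equiv), Cs2CO3 (1.2 equiv), THF, 0 °C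
Reagents that add atoms: 3-methylbut-2-en-1-yl acetate, CC(C)=CCOC(C)=O
Why: Tsuji–Trost allylic alkylation with dearomatisation, in which the π-prenyl complex of palladium is attacked at its unsubstituted terminus by C6 (the carbon flanked by O5 and O7 and so the most nucleophilic site of the phloroglucinol anion, C8 being shielded by its branched substituent), should create the quaternary centre, the chiral ligand pocket choosing the face of the flat ring that leads to the 6R epimer since the remote stereocentres exert little bias.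

Step 19
Reactants: 36 methyl (3R)-3-[(6R)-6-{[(1S,2R)-3,3-dimethyl-2-(prop-1-en-2-yl)cyclobutyl]methyl}-5-hydroxy-2,2-dimethyl-6-(3-methylbut-2-en-1-yl)-4,7-dioxo-3,4,6,7-tetrahydro-2H-chromen-8-yl]hexanoate
Product: 37 (3R)-3-[(6R)-6-{[(1S,2R)-3,3-dimethyl-2-(prop-1-en-2-yl)cyclobutyl]methyl}-5-hydroxy-2,2-dimethyl-6-(3-methylbut-2-en-1-yl)-4,7-dioxo-3,4,6,7-tetrahydro-2H-chromen-8-yl]hexanoic acid (target)
Conditions: LiOH (4 equiv), THF/MeOH/H2O, 0 °C → rt; 0.5 M aq. HCl to pH 4 at 0 °C
Reagents that add atoms: lithium hydroxide, [Li+].[OH-]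
Why: saponification of the methyl ester under mild basic conditions should leave the β-triketone (present as its stabilised enolate), the quaternary centre and the acid-sensitive prenyl and isopropenylcyclobutane groups untouched, with only a brief, cold, weakly acidic work-up.

Compound list
1 | 2,2-dimethylpent-4-enal | C=CCC(C)(C)C=O | starting material
2 | 3,3-dimethylhex-5-enenitrile | C=CCC(C)(C)CC#N | intermediate
3 | rac-3,3-dimethyl-4-(oxiran-2-yl)butanenitrile | N#CCC(C)(C)CC1CO1 | intermediate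
4 | 3,3-dimethyl-4-[(2R)-oxiran-2-yl]butanenitrile | N#CCC(C)(C)C[C@@H]1CO1 | intermediate
5 | (1S,4R)-4-(hydroxymethyl)-2,2-dimethylcyclobutane-1-carbonitrile (trans) | N#C[C@H]1[C@H](CO)CC1(C)C | intermediate
6 | ethynyl(trimethyl)silane (trimethylsilylacetylene) | C#C[Si](C)(C)C | starting material
7 | [(trimethylsilyl)ethynyl]lithium | [Li]C#C[Si](C)(C)C | intermediate (not isolated)
8 | [(1R,2S)-2-cyano-3,3-dimethylcyclobutyl]methyl trifluoromethanesulfonate | N#C[C@H]1[C@H](COS(=O)(=O)C(F)(F)F)CC1(C)C | intermediate (not isolated)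
9 | (1S,4S)-2,2-dimethyl-4-[3-(trimethylsilyl)prop-2-yn-1-yl]cyclobutane-1-carbonitrile | N#C[C@H]1[C@H](CC#C[Si](C)(C)C)CC1(C)C | intermediate
10 | 1-{(1S,4S)-2,2-dimethyl-4-[3-(trimethylsilyl)prop-2-yn-1-yl]cyclobutyl}ethan-1-imine (N-lithio salt in the flask) | CC(=N)[C@H]1[C@H](CC#C[Si](C)(C)C)CC1(C)C | intermediate (not isolated)
11 | 1-{(1S,4S)-2,2-dimethyl-4-[3-(trimethylsilyl)prop-2-yn-1-yl]cyclobutyl}ethan-1-one (trans shown; any cis epimer converges in the same flask) | CC(=O)[C@H]1[C@H](CC#C[Si](C)(C)C)CC1(C)C | intermediate (not isolated)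
12 | 1-[(1S,4R)-2,2-dimethyl-4-(prop-2-yn-1-yl)cyclobutyl]ethan-1-one (trans) | CC(=O)[C@H]1[C@H](CC#C)CC1(C)C | intermediate
13 | (2R,3R)-1,1-dimethyl-2-(prop-1-en-2-yl)-3-(prop-2-yn-1-yl)cyclobutane (trans) | C=C(C)[C@H]1[C@H](CC#C)CC1(C)C | intermediate
14 | {3-[(1S,2R)-3,3-dimethyl-2-(prop-1-en-2-yl)cyclobutyl]prop-1-yn-1-yl}lithium | [Li]C#CC[C@@H]1CC(C)(C)[C@H]1C(C)=C | intermediate (not isolated)
15 | lithium 3-[(1S,2R)-3,3-dimethyl-2-(prop-1-en-2-yl)cyclobutyl]prop-1-yn-1-olate | [Li]OC#CC[C@@H]1CC(C)(C)[C@H]1C(C)=C | intermediate (not isolated)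
16 | triisopropyl({3-[(1S,2R)-3,3-dimethyl-2-(prop-1-en-2-yl)cyclobutyl]prop-1-yn-1-yl}oxy)silane | C=C(C)[C@H]1[C@H](CC#CO[Si](C(C)C)(C(C)C)C(C)C)CC1(C)C | intermediate
17 | acetylene | C#C | starting material
18 | lithium acetylide (ethynyllithium) | [Li]C#C | intermediate (not isolated)
19 | lithium ethynolate | [Li]OC#C | intermediate (not isolated)
20 | (ethynyloxy)triisopropylsilane | C#CO[Si](C(C)C)(C(C)C)C(C)C | intermediate
21 | 3-propylpentanedioic acid | CCCC(CC(=O)O)CC(=O)O | starting material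
22 | 4-propyloxane-2,6-dione | CCCC1CC(=O)OC(=O)C1 | intermediate
23 | (3S)-3-(2-methoxy-2-oxoethyl)hexanoic acid | OC(=O)C[C@H](CCC)CC(=O)OC | intermediate
24 | methyl (3R)-5-chloro-5-oxo-3-propylpentanoate | ClC(=O)C[C@H](CCC)CC(=O)OC | intermediate
25 | methyl (3R)-3-(2-oxoethenyl)hexanoate (ketene) | O=C=C[C@H](CCC)CC(=O)OC | intermediate (not isolated)
26 | methyl (3R)-3-[3-{[(1S,2R)-3,3-dimethyl-2-(prop-1-en-2-yl)cyclobutyl]methyl}-4-oxo-2-[(triisopropylsilyl)oxy]cyclobut-2-en-1-yl]hexanoate (both epimers at the ring sp3 carbon) | O=C1C(C[C@@H]2CC(C)(C)[C@H]2C(C)=C)=C(O[Si](C(C)C)(C(C)C)C(C)C)C1[C@H](CCC)CC(=O)OC | intermediate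
27 | methyl (3R)-3-[3-{[(1S,2R)-3,3-dimethyl-2-(prop-1-en-2-yl)cyclobutyl]methyl}-4-oxo-2-[(triisopropylsilyl)oxy]buta-1,3-dien-1-yl]hexanoate (vinylketene) | O=C=C(C[C@@H]1CC(C)(C)[C@H]1C(C)=C)C(O[Si](C(C)C)(C(C)C)C(C)C)=C[C@H](CCC)CC(=O)OC | intermediate (not isolated)
28 | methyl (3R)-3-[2-{1-{[(1S,2R)-3,3-dimethyl-2-(prop-1-en-2-yl)cyclobutyl]methyl}-4-oxo-2-[(triisopropylsilyl)oxy]cyclobut-2-en-1-yl}-2-[(triisopropylsilyl)oxy]ethenyl]hexanoate (4-vinylcyclobutenone; both epimers at the ring sp3 carbon) | O=C1C=C(O[Si](C(C)C)(C(C)C)C(C)C)C1(C[C@@H]2CC(C)(C)[C@H]2C(C)=C)C(O[Si](C(C)C)(C(C)C)C(C)C)=C[C@H](CCC)CC(=O)OC | intermediate (not isolated)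
29 | dienylketene: methyl (3R)-3-[3-{[(1S,2R)-3,3-dimethyl-2-(prop-1-en-2-yl)cyclobutyl]methyl}-6-oxo-2,4-bis[(triisopropylsilyl)oxy]hexa-1,3,5-trien-1-yl]hexanoate | O=C=CC(O[Si](C(C)C)(C(C)C)C(C)C)=C(C[C@@H]1CC(C)(C)[C@H]1C(C)=C)C(O[Si](C(C)C)(C(C)C)C(C)C)=C[C@H](CCC)CC(=O)OC | intermediate (not isolated)
30 | methyl (3R)-3-[3-{[(1S,2R)-3,3-dimethyl-2-(prop-1-en-2-yl)cyclobutyl]methyl}-6-oxo-2,4-bis[(triisopropylsilyl)oxy]cyclohexa-2,4-dien-1-yl]hexanoate (both epimers at ring C1) | O=C1C=C(O[Si](C(C)C)(C(C)C)C(C)C)C(C[C@@H]2CC(C)(C)[C@H]2C(C)=C)=C(O[Si](C(C)C)(C(C)C)C(C)C)C1[C@H](CCC)CC(=O)OC | intermediate (not isolated)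
31 | methyl (3R)-3-[3-{[(1S,2R)-3,3-dimethyl-2-(prop-1-en-2-yl)cyclobutyl]methyl}-6-hydroxy-2,4-bis[(triisopropylsilyl)oxy]phenyl]hexanoate | Oc1cc(O[Si](C(C)C)(C(C)C)C(C)C)c(C[C@@H]2CC(C)(C)[C@H]2C(C)=C)c(O[Si](C(C)C)(C(C)C)C(C)C)c1[C@H](CCC)CC(=O)OC | intermediate
32 | methyl (3R)-3-[3-{[(1S,2R)-3,3-dimethyl-2-(prop-1-en-2-yl)cyclobutyl]methyl}-6-[(3-methylbut-2-enoyl)oxy]-2,4-bis[(triisopropylsilyl)oxy]phenyl]hexanoate | CC(C)=CC(=O)Oc1cc(O[Si](C(C)C)(C(C)C)C(C)C)c(C[C@@H]2CC(C)(C)[C@H]2C(C)=C)c(O[Si](C(C)C)(C(C)C)C(C)C)c1[C@H](CCC)CC(=O)OC | intermediate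
33 | methyl (3R)-3-[3-{[(1S,2R)-3,3-dimethyl-2-(prop-1-en-2-yl)cyclobutyl]methyl}-6-hydroxy-5-(3-methylbut-2-enoyl)-2,4-bis[(triisopropylsilyl)oxy]phenyl]hexanoate | CC(C)=CC(=O)c1c(O)c([C@H](CCC)CC(=O)OC)c(O[Si](C(C)C)(C(C)C)C(C)C)c(C[C@@H]2CC(C)(C)[C@H]2C(C)=C)c1O[Si](C(C)C)(C(C)C)C(C)C | intermediate (not isolated)
34 | methyl (3R)-3-[6-{[(1S,2R)-3,3-dimethyl-2-(prop-1-en-2-yl)cyclobutyl]methyl}-2,2-dimethyl-4-oxo-5,7-bis[(triisopropylsilyl)oxy]-3,4-dihydro-2H-chromen-8-yl]hexanoate | CC1(C)CC(=O)c2c(O[Si](C(C)C)(C(C)C)C(C)C)c(C[C@@H]3CC(C)(C)[C@H]3C(C)=C)c(O[Si](C(C)C)(C(C)C)C(C)C)c([C@H](CCC)CC(=O)OC)c2O1 | intermediate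
35 | methyl (3R)-3-[6-{[(1S,2R)-3,3-dimethyl-2-(prop-1-en-2-yl)cyclobutyl]methyl}-5,7-dihydroxy-2,2-dimethyl-4-oxo-3,4-dihydro-2H-chromen-8-yl]hexanoate | CC1(C)CC(=O)c2c(O)c(C[C@@H]3CC(C)(C)[C@H]3C(C)=C)c(O)c([C@H](CCC)CC(=O)OC)c2O1 | intermediate
36 | methyl (3R)-3-[(6R)-6-{[(1S,2R)-3,3-dimethyl-2-(prop-1-en-2-yl)cyclobutyl]methyl}-5-hydroxy-2,2-dimethyl-6-(3-methylbut-2-en-1-yl)-4,7-dioxo-3,4,6,7-tetrahydro-2H-chromen-8-yl]hexanoate | C=C(C)[C@H]1[C@H](C[C@]2(CC=C(C)C)C(=O)C([C@H](CCC)CC(=O)OC)=C3OC(C)(C)CC(=O)C3=C2O)CC1(C)C | intermediate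
37 | (3R)-3-[(6R)-6-{[(1S,2R)-3,3-dimethyl-2-(prop-1-en-2-yl)cyclobutyl]methyl}-5-hydroxy-2,2-dimethyl-6-(3-methylbut-2-en-1-yl)-4,7-dioxo-3,4,6,7-tetrahydro-2H-chromen-8-yl]hexanoic acid | C=C(C)[C@H]1[C@H](C[C@]2(CC=C(C)C)C(=O)C([C@H](CCC)CC(=O)O)=C3OC(C)(C)CC(=O)C3=C2O)CC1(C)C | target

Total step count: 19.
Longest linear sequence: 15 steps (steps 1–8, then 13–19); step 9 and steps 10–12 are side branches.

Steps most likely to fail

Step 18. What may go wrong: poor facial selectivity at C6, together with competing O-prenylation or C8-prenylation. Fallback: setting out from 35, the phloroglucinol dianion is C-prenylated without a catalyst (NaOMe, MeOH, 0 °C, 1-bromo-3-methylbut-2-ene), which should give 36 together with its C6 epimer, methyl (3R)-3-[(6S)-6-{[(1S,2R)-3,3-dimethyl-2-(prop-1-en-2-yl)cyclobutyl]methyl}-5-hydroxy-2,2-dimethyl-6-(3-methylbut-2-en-1-yl)-4,7-dioxo-3,4,6,7-tetrahydro-2H-chromen-8-yl]hexanoate F1. Because the other three stereocentres are already fixed, the two products are diastereomers and are separated by preparative HPLC; the route is rejoined at 36.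

Step 16. What may go wrong: inefficient recombination of the photochemically formed radical pair at the crowded C4a position, loss of the acyl group back to 31, or secondary photoreactions of the product ketone. Fallback: setting out from 31, Casnati–Skattebøl ortho-formylation (MgCl2, Et3N, paraformaldehyde, MeCN, reflux) should give methyl (3R)-3-[3-{[(1S,2R)-3,3-dimethyl-2-(prop-1-en-2-yl)cyclobutyl]methyl}-5-formyl-6-hydroxy-2,4-bis[(triisopropylsilyl)oxy]phenyl]hexanoate F2. Addition of MeMgBr (2.2 equiv, THF, −78 °C) gives the 5-(1-hydroxyethyl) compound F3 (both carbinol epimers), MnO2 (CH2Cl2, rt) oxidises it to the 5-acetyl compound F4, and Kabbe condensation (pyrrolidine, acetone, MeOH, rt → 50 °C) closes the 2,2-dimethylpyranone on the only free phenol. The route is rejoined at 34.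

Step 4. What may go wrong: ring closure at the terminal epoxide carbon (five-membered ring) or intermolecular epoxide opening instead of the four-membered closure. Fallback: setting out from 4, the epoxide is opened at its terminal carbon with sodium benzyloxide (BnOH, NaH, THF, 60 °C) to (5R)-6-(benzyloxy)-5-hydroxy-3,3-dimethylhexanenitrile F5. Mesylation (MsCl, Et3N, CH2Cl2, 0 °C) gives (2R)-1-(benzyloxy)-5-cyano-4,4-dimethylpentan-2-yl methanesulfonate F6, and KN(SiMe3)2 (THF, −78 → 0 °C) closes the ring by 4-exo-tet displacement of the secondary sulfonate with inversion, giving (1S,4R)-4-[(benzyloxy)methyl]-2,2-dimethylcyclobutane-1-carbonitrile F7. Hydrogenolysis (H2, Pd/C, EtOAc) returns the route at 5.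

Further compounds
F1 | step 18 | methyl (3R)-3-[(6S)-6-{[(1S,2R)-3,3-dimethyl-2-(prop-1-en-2-yl)cyclobutyl]methyl}-5-hydroxy-2,2-dimethyl-6-(3-methylbut-2-en-1-yl)-4,7-dioxo-3,4,6,7-tetrahydro-2H-chromen-8-yl]hexanoate | C=C(C)[C@H]1[C@H](C[C@@]2(CC=C(C)C)C(=O)C([C@H](CCC)CC(=O)OC)=C3OC(C)(C)CC(=O)C3=C2O)CC1(C)C
F2 | step 16 | methyl (3R)-3-[3-{[(1S,2R)-3,3-dimethyl-2-(prop-1-en-2-yl)cyclobutyl]methyl}-5-formyl-6-hydroxy-2,4-bis[(triisopropylsilyl)oxy]phenyl]hexanoate | O=Cc1c(O)c([C@H](CCC)CC(=O)OC)c(O[Si](C(C)C)(C(C)C)C(C)C)c(C[C@@H]2CC(C)(C)[C@H]2C(C)=C)c1O[Si](C(C)C)(C(C)C)C(C)C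
F3 | step 16 | methyl (3R)-3-[3-{[(1S,2R)-3,3-dimethyl-2-(prop-1-en-2-yl)cyclobutyl]methyl}-6-hydroxy-5-(1-hydroxyethyl)-2,4-bis[(triisopropylsilyl)oxy]phenyl]hexanoate (both carbinol epimers) | CC(O)c1c(O)c([C@H](CCC)CC(=O)OC)c(O[Si](C(C)C)(C(C)C)C(C)C)c(C[C@@H]2CC(C)(C)[C@H]2C(C)=C)c1O[Si](C(C)C)(C(C)C)C(C)C
F4 | step 16 | methyl (3R)-3-[5-acetyl-3-{[(1S,2R)-3,3-dimethyl-2-(prop-1-en-2-yl)cyclobutyl]methyl}-6-hydroxy-2,4-bis[(triisopropylsilyl)oxy]phenyl]hexanoate | CC(=O)c1c(O)c([C@H](CCC)CC(=O)OC)c(O[Si](C(C)C)(C(C)C)C(C)C)c(C[C@@H]2CC(C)(C)[C@H]2C(C)=C)c1O[Si](C(C)C)(C(C)C)C(C)C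
F5 | step 4 | (5R)-6-(benzyloxy)-5-hydroxy-3,3-dimethylhexanenitrile | N#CCC(C)(C)C[C@@H](O)COCc1ccccc1
F6 | step 4 | (2R)-1-(benzyloxy)-5-cyano-4,4-dimethylpentan-2-yl methanesulfonate | N#CCC(C)(C)C[C@@H](OS(C)(=O)=O)COCc1ccccc1
F7 | step 4 | (1S,4R)-4-[(benzyloxy)methyl]-2,2-dimethylcyclobutane-1-carbonitrile | N#C[C@H]1[C@H](COCc2ccccc2)CC1(C)C
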